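At late times in a resolution I watch one ratio, [left-handed substrate]/[right-handed substrate], since the excess of right-handed substrate among what is left of the two is that ratio in another form.

- gamma: left-handed substrate 0.10 M; right-handed substrate 0.10 M; coupling partner 0.40 M; precatalyst 3.3 mM; run made earlier
- flask: left-handed substrate 0.10 M; coupling partner 0.200 M; precatalyst 3.3 mM; right-handed substrate 0.10 M; time 4.0 d

gamma run (percent of the left-handed substrate and right-handed substrate together charged)

| time / h | right-handed substrate / % | left-handed substrate / % | left-handed product / % |
|---|---|---|---|
| 3.00 | 48 | 30 | 20 |
| 6.00 | 51 | 12 | 37 |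
| 8.00 | 50 | 10 | 45 |
| 12.0 | 45 | 2 | 48 |
| 15.0 | 48 | 3 | 52 |
| 20.0 | 45 | 0 | 49 |

(scatter of a reading: 2 percentage points)

1. whether the excess of right-handed substrate over left-handed substrate among what is left of the two reaches 95% by 4.0 d (yes / no)
2. the highest excess of right-handed substrate over left-handed substrate among what is left of the two up to 4.0 d

- free catalyst is single-handed; left-handed substrate and right-handed substrate are mirror images of each other, charged as a racemate, each of them at the stated concentration
- reactions considered so far: free catalyst + left-handed substrate <-> catalyst intermediate A; free catalyst + right-handed substrate <-> catalyst intermediate B; coupling partner + catalyst intermediate A -> free catalyst + left-handed product; coupling partner + catalyst intermediate B -> free catalyst + right-handed product; coupling partner -> decomposition product; precatalyst -> free catalyst; free catalyst -> spent catalyst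

An excess of 95% asks the natural logarithm of that ratio to fall from zero by 3.66. My bench rule is a pseudo-first-order reckoning. At 6.00 h in the gamma run the right-handed substrate reads 51%, while the left-handed substrate has gone from half of the total charge to 12%, so I read a rate constant of 0.238 h⁻¹.

I scale this by the middle level of the coupling partner, which is 0.150 M in the asked flask against 0.350 M in the gamma run. That gives 0.102 h⁻¹ for the asked flask. Dividing the logarithm by this rate constant gives 35.9 h, my resolution time, the time by this reckoning that a flask needs to reach the wanted excess at unchanged catalyst activity.

The rule stops being tested at the last gamma reading, 20.0 h. My resolution time is 1.79 times that span, so the later part of it is an extrapolation about the catalyst.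

The forecast says yes, with a top of 99% in a range from 90% to 100%, and judges that “catalyst death and partner decomposition look slow”. It reckons 40 to 50 h where I reckon 35.9 h.

The flask gives no, with a top of 90.5%.

    free catalyst + left-handed substrate ⇌ catalyst intermediate A (K = 110 L mol⁻¹, k = 1800 L mol⁻¹ h⁻¹)
    free catalyst + right-handed substrate ⇌ catalyst intermediate B (K = 6.10 L mol⁻¹, k = 11000 L mol⁻¹ h⁻¹)
    coupling partner + catalyst intermediate A → free catalyst + left-handed product (k = 16.0 L mol⁻¹ h⁻¹)
    coupling partner + catalyst intermediate B → free catalyst + right-handed product (k = 5.30 L mol⁻¹ h⁻¹)
    coupling partner → decomposition product (k = 2.40 × 10⁻⁴ h⁻¹)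
    precatalyst → free catalyst (k = 2.80 h⁻¹)
    free catalyst → spent catalyst (k = 0.200 h⁻¹)

In the asked flask spent catalyst stands at 22.0% after 0.400 d and at 95.8% after 2.00 d, when the excess is 89.6%, and my resolution time of 35.9 h falls between those two times. The main reason the top of the asked flask stays below 95% is the reverse step, catalyst intermediate A to free catalyst + left-handed substrate: in the run without that step, the top rises from 90.5% to 100%. Scaled by catalyst charge, the resolution time of the neighbour with 0.0056 M of precatalyst is 21.2 h, and that neighbour reaches 97.7%.

The runs are calculated for substances that don't exist.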